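**Retrosynthetic overview**

1. Ring B is a benzene ring with C1' bonded to chroman C2, OMe on C3' and OH on C5'. This 1,3-dioxygenated, 5-substituted pattern is the aromatised form of a 5-substituted cyclohexane-1,3-dione, so the target is taken back (MOM removal, dehydrogenation, enol O-methylation) to dione 21.
2. Dione 21 is cut at C1'–C2' and C3'–C4' into the chromanyl enone 16 and dimethyl malonate (Michael–Claisen annulation with ester hydrolysis and decarboxylation).
3. Enone 16 comes from (R)-2-vinylchroman 14 by cross-metathesis. Vinylchroman 14 comes from phenol allylic carbonate 13 by palladium-catalysed asymmetric allylic etherification, which closes the pyran ring at O1–C2 and sets the only stereocentre.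
4. Carbonate 13 is built from salicylaldehyde 8 by methylenation and hydroboration/B-alkyl Suzuki coupling. Ring A comes from 5-methoxyresorcinol by two directed ortho-metalations (prenyl to C8, formyl to the future C4a). The C7 oxygen is kept as a MOM ether to the end because the annulation is strongly basic.
5. Ring order: ring A (bought), pyran ring (step 8), ring B (closed in step 10, aromatised in step 13).

Key step: step 10

Assumption: the route is written for the ligand enantiomer that gives the (R)-chroman with the (E)-carbonate 13.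

**Route**

Step 1
Reactants: 1 5-methoxyresorcinol
Product: 2 1-methoxy-3,5-bis(methoxymethoxy)benzene
Conditions: NaH (2.4 equiv), MOMCl (2.4 equiv), DMF, 0 → 25 °C
Reagents that add atoms: chloromethyl methyl ether, COCCl
Why: Williamson-type O-alkylation of both phenoxides by the reactive α-chloro ether should give the bis-acetal, which serves as protecting and directing group for the two metalations that follow.

Step 2
Reactants: 2 1-methoxy-3,5-bis(methoxymethoxy)benzene; 3 prenyl bromide
Product: 5 5-methoxy-1,3-bis(methoxymethoxy)-2-(3-methylbut-2-en-1-yl)benzene, via aryllithium 4 (not isolated)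
Conditions: n-BuLi (1.1 equiv), THF, 0 °C; CuBr·SMe2 (1.0 equiv), −40 °C; 3 (1.2 equiv), −40 → 25 °C
Reagents that add atoms: none
Why: Directed ortho-metalation should occur at the carbon flanked by the two OMOM groups (a stronger directing pair than OMOM/OMe), and the arylcopper formed on transmetalation should couple with prenyl bromide at its primary carbon.

Step 3
Reactants: 5 5-methoxy-1,3-bis(methoxymethoxy)-2-(3-methylbut-2-en-1-yl)benzene
Product: 7 6-methoxy-2,4-bis(methoxymethoxy)-3-(3-methylbut-2-en-1-yl)benzaldehyde, via aryllithium 6 (not isolated)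
Conditions: n-BuLi (1.3 equiv), TMEDA (1.3 equiv), THF, −20 → 0 °C; DMF (3 equiv), 0 → 25 °C; aq. NH4Cl
Reagents that add atoms: N,N-dimethylformamide, CN(C)C=O
Why: A second directed ortho-metalation should take the only remaining ring position type (two symmetry-equivalent carbons, each between OMOM and OMe), kinetically ahead of the benzylic–allylic CH2, and formylation of the aryllithium with DMF gives the aldehyde.

Step 4
Reactants: 7 6-methoxy-2,4-bis(methoxymethoxy)-3-(3-methylbut-2-en-1-yl)benzaldehyde
Product: 8 2-hydroxy-6-methoxy-4-(methoxymethoxy)-3-(3-methylbut-2-en-1-yl)benzaldehyde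
Conditions: aq. HCl (2 M, 1.5 equiv), MeOH–THF, 25 °C, stopped at mono-cleavage
Reagents that add atoms: none
Why: Acid-catalysed acetal cleavage should be faster for the MOM group ortho to the formyl group, whose released phenol is held by a hydrogen bond to the carbonyl, so the para MOM ether stays; any over-cleaved diol can be returned to 8 by para-selective MOM protection.

Step 5
Reactants: 8 2-hydroxy-6-methoxy-4-(methoxymethoxy)-3-(3-methylbut-2-en-1-yl)benzaldehyde
Product: 9 3-methoxy-5-(methoxymethoxy)-6-(3-methylbut-2-en-1-yl)-2-vinylphenol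
Conditions: Ph3PCH3Br (2.5 equiv), KOtBu (2.5 equiv), THF, 0 → 40 °C
Reagents that add atoms: methyltriphenylphosphonium bromide, C[P+](c1ccccc1)(c1ccccc1)c1ccccc1.[Br-]
Why: Wittig methylenation with the non-stabilised ylide should convert the aldehyde to the styrene, one equivalent of base being taken up by the phenol.

Step 6
Reactants: 9 3-methoxy-5-(methoxymethoxy)-6-(3-methylbut-2-en-1-yl)-2-vinylphenol; 10 (E)-3-iodoprop-2-en-1-ol
Product: 12 (E)-5-[2-hydroxy-6-methoxy-4-(methoxymethoxy)-3-(3-methylbut-2-en-1-yl)phenyl]pent-2-en-1-ol, via alkylborane 11 (not isolated)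
Conditions: 9-BBN (2.2 equiv), THF, 0 → 25 °C; then 10 (1.2 equiv), PdCl2(dppf)·CH2Cl2 (5 mol %), aq. NaOH (3 M), 50 °C
Reagents that add atoms: none
Why: Anti-Markovnikov hydroboration of the terminal styrene by 9-BBN (much faster than at the trisubstituted prenyl alkene; the excess covers the phenol) followed by B-alkyl Suzuki–Miyaura coupling with the vinyl iodide should give the allylic alcohol with the E geometry retained.

Step 7
Reactants: 12 (E)-5-[2-hydroxy-6-methoxy-4-(methoxymethoxy)-3-(3-methylbut-2-en-1-yl)phenyl]pent-2-en-1-ol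
Product: 13 (E)-5-[2-hydroxy-6-methoxy-4-(methoxymethoxy)-3-(3-methylbut-2-en-1-yl)phenyl]pent-2-en-1-yl methyl carbonate
Conditions: ClCO2Me (1.1 equiv), pyridine (2 equiv), CH2Cl2, −20 °C
Reagents that add atoms: methyl chloroformate, COC(=O)Cl
Why: Chemoselective acylation with the chloroformate should take the primary allylic alcohol, since the phenol is flanked by two ortho carbon substituents and is not deprotonated by pyridine.

Step 8
Reactants: 13 (E)-5-[2-hydroxy-6-methoxy-4-(methoxymethoxy)-3-(3-methylbut-2-en-1-yl)phenyl]pent-2-en-1-yl methyl carbonate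
Product: 14 (R)-5-methoxy-7-(methoxymethoxy)-8-(3-methylbut-2-en-1-yl)-2-vinylchroman
Conditions: Pd2(dba)3·CHCl3 (2 mol %), trans-N,N'-bis(2-diphenylphosphinobenzoyl)-1,2-diaminocyclohexane (6 mol %, the enantiomer that furnishes the (R)-chroman), AcOH (1 equiv), CH2Cl2 (0.05 M), 25 °C
Reagents that add atoms: none
Why: In this Trost asymmetric allylic alkylation (intramolecular allylic etherification) zerovalent palladium ionises the carbonate, and the phenol closes 6-exo on the tether-bearing allyl terminus inside the chiral pocket of the ligand, which sets C2 as (R) while acetic acid speeds equilibration of the diastereomeric π-allyl complexes.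

Step 9
Reactants: 14 (R)-5-methoxy-7-(methoxymethoxy)-8-(3-methylbut-2-en-1-yl)-2-vinylchroman; 15 methyl vinyl ketone
Product: 16 (E)-4-[(R)-5-methoxy-7-(methoxymethoxy)-8-(3-methylbut-2-en-1-yl)chroman-2-yl]but-3-en-2-one
Conditions: 15 (5 equiv), second-generation Hoveyda–Grubbs catalyst RuCl2(H2IMes)(=CH-C6H4-2-OiPr) (5 mol %), CH2Cl2, 40 °C
Reagents that add atoms: none
Why: Olefin cross-metathesis between the monosubstituted vinyl group and the electron-poor enone should give the E-enone, the trisubstituted prenyl alkene reacting far more slowly with the ruthenium carbene and C2 staying untouched.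

Step 10
Reactants: 16 (E)-4-[(R)-5-methoxy-7-(methoxymethoxy)-8-(3-methylbut-2-en-1-yl)chroman-2-yl]but-3-en-2-one; 17 dimethyl malonate
Product: 21 5-[(R)-5-methoxy-7-(methoxymethoxy)-8-(3-methylbut-2-en-1-yl)chroman-2-yl]cyclohexane-1,3-dione, via Michael adduct 18 (not isolated), via cyclic keto ester 19 (not isolated), via dioxo acid 20 (not isolated)
Conditions: 17 (1.5 equiv), NaOMe (0.2 equiv), MeOH, 0 → 25 °C; NaOMe (2.0 equiv), 65 °C; aq. NaOH (2 M), 65 °C; aq. HCl to pH 3, 50 °C
Reagents that add atoms: none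
Why: Malonate anion, kept in excess over the catalytic methoxide, should add in a Michael fashion to the enone β-carbon (the carbon bonded to chroman C2) to give 18; with stoichiometric methoxide the methyl ketone enolate then attacks one malonate ester in a Claisen (Dieckmann-type) condensation, driven by formation of the β-diketone enolate of 19, and saponification followed by mild acidification removes the extra carboxyl as CO2. The closest known reaction type is the dimedone synthesis, the Michael–Claisen annulation of alkyl-substituted enones with malonate. The one ring formed, the future ring B, closes by a 6-exo-trig acyl substitution of the enolate carbon on the ester carbonyl. No lasting stereocentre arises, because the former β-carbon becomes C5 of a dione with two identical ring arms and the transient centres of 19 vanish with the ester. The step needs 1,4- rather than 1,2-addition and no deprotonation of the γ C2–H, which the soft and far more acidic malonate and the low methoxide concentration during the Michael stage should secure; once the addition is done, C2 is an ordinary ether carbon with no leaving group β to any enolate, so its (R) configuration is carried through, and the MOM ether and the prenyl group are inert to base.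

Step 11
Reactants: 21 5-[(R)-5-methoxy-7-(methoxymethoxy)-8-(3-methylbut-2-en-1-yl)chroman-2-yl]cyclohexane-1,3-dione
Product: 22 3-methoxy-5-[(R)-5-methoxy-7-(methoxymethoxy)-8-(3-methylbut-2-en-1-yl)chroman-2-yl]cyclohex-2-en-1-one (both C5 epimers)
Conditions: Me3SiCHN2 (1.5 equiv), MeOH–toluene (1:4), 0 → 25 °C
Reagents that add atoms: (trimethylsilyl)diazomethane, C[Si](C)(C)C=[N+]=[N-]
Why: O-methylation of the acidic enol by the diazoalkane under neutral conditions should give the vinylogous ester, and since the dione is symmetric either oxygen leads to the same constitution, the C5 epimers converging on aromatisation.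

Step 12
Reactants: 22 3-methoxy-5-[(R)-5-methoxy-7-(methoxymethoxy)-8-(3-methylbut-2-en-1-yl)chroman-2-yl]cyclohex-2-en-1-one
Product: 24 3-methoxy-6-(phenylselanyl)-5-[(R)-5-methoxy-7-(methoxymethoxy)-8-(3-methylbut-2-en-1-yl)chroman-2-yl]cyclohex-2-en-1-one, via lithium dienolate 23 (not isolated)
Conditions: LiN(i-Pr)2 (1.1 equiv), THF, −78 °C; PhSeCl (1.05 equiv), −78 °C, fast addition; aq. NH4Cl
Reagents that add atoms: benzeneselenenyl chloride, Cl[Se]c1ccccc1
Why: Kinetic α'-deprotonation of the 3-alkoxyenone at C6 and α-selenenylation of the enolate (Reich–Sharpless) should outrun any addition of the selenium electrophile to the prenyl alkene at −78 °C with one equivalent of reagent.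

Step 13
Reactants: 24 3-methoxy-6-(phenylselanyl)-5-[(R)-5-methoxy-7-(methoxymethoxy)-8-(3-methylbut-2-en-1-yl)chroman-2-yl]cyclohex-2-en-1-one
Product: 27 3-methoxy-5-[(R)-5-methoxy-7-(methoxymethoxy)-8-(3-methylbut-2-en-1-yl)chroman-2-yl]phenol, via selenoxide 25 (not isolated), via cyclohexadienone 26 (not isolated)
Conditions: mCPBA (1.0 equiv), CH2Cl2, −78 °C; i-Pr2NH (3 equiv), −78 → 25 °C
Reagents that add atoms: none
Why: Oxidation of the selenide and selenoxide syn-elimination toward C5–H should give the cross-conjugated dienone, which tautomerises through its doubly vinylogous C4–H to the phenol, while the amine traps the selenenic acid before it can add to the prenyl alkene.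

Step 14
Reactants: 27 3-methoxy-5-[(R)-5-methoxy-7-(methoxymethoxy)-8-(3-methylbut-2-en-1-yl)chroman-2-yl]phenol
Product: 28 (R)-2-(3-hydroxy-5-methoxyphenyl)-5-methoxy-8-(3-methylbut-2-en-1-yl)chroman-7-ol
Conditions: aq. HCl (3 M), MeOH, 40 °C
Reagents that add atoms: none
Why: Acid-catalysed methanolysis of the MOM acetal should free the C7 phenol under conditions mild enough for the prenyl group, and C2 is not ionised because the meta-oxygenated ring B does not stabilise a benzylic cation.

**Compound list**

1 | 5-methoxyresorcinol | COc1cc(O)cc(O)c1 | starting material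
2 | 1-methoxy-3,5-bis(methoxymethoxy)benzene | COCOc1cc(OC)cc(OCOC)c1 | intermediate
3 | prenyl bromide (1-bromo-3-methylbut-2-ene) | CC(C)=CCBr | starting material
4 | [4-methoxy-2,6-bis(methoxymethoxy)phenyl]lithium (not isolated) | [Li]c1c(OCOC)cc(OC)cc1OCOC | intermediate
5 | 5-methoxy-1,3-bis(methoxymethoxy)-2-(3-methylbut-2-en-1-yl)benzene | COCOc1cc(OC)cc(OCOC)c1CC=C(C)C | intermediate
6 | [6-methoxy-2,4-bis(methoxymethoxy)-3-(3-methylbut-2-en-1-yl)phenyl]lithium (not isolated) | [Li]c1c(OC)cc(OCOC)c(CC=C(C)C)c1OCOC | intermediate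
7 | 6-methoxy-2,4-bis(methoxymethoxy)-3-(3-methylbut-2-en-1-yl)benzaldehyde | O=Cc1c(OC)cc(OCOC)c(CC=C(C)C)c1OCOC | intermediate
8 | 2-hydroxy-6-methoxy-4-(methoxymethoxy)-3-(3-methylbut-2-en-1-yl)benzaldehyde | O=Cc1c(OC)cc(OCOC)c(CC=C(C)C)c1O | intermediate
9 | 3-methoxy-5-(methoxymethoxy)-6-(3-methylbut-2-en-1-yl)-2-vinylphenol | C=Cc1c(OC)cc(OCOC)c(CC=C(C)C)c1O | intermediate
10 | (E)-3-iodoprop-2-en-1-ol | OC/C=C/I | starting material
11 | 9-{2-[2-hydroxy-6-methoxy-4-(methoxymethoxy)-3-(3-methylbut-2-en-1-yl)phenyl]ethyl}-9-borabicyclo[3.3.1]nonane (not isolated) | Oc1c(CCB2C3CCCC2CCC3)c(OC)cc(OCOC)c1CC=C(C)C | intermediate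
12 | (E)-5-[2-hydroxy-6-methoxy-4-(methoxymethoxy)-3-(3-methylbut-2-en-1-yl)phenyl]pent-2-en-1-ol | OC/C=C/CCc1c(OC)cc(OCOC)c(CC=C(C)C)c1O | intermediate
13 | (E)-5-[2-hydroxy-6-methoxy-4-(methoxymethoxy)-3-(3-methylbut-2-en-1-yl)phenyl]pent-2-en-1-yl methyl carbonate | COC(=O)OC/C=C/CCc1c(OC)cc(OCOC)c(CC=C(C)C)c1O | intermediate
14 | (R)-5-methoxy-7-(methoxymethoxy)-8-(3-methylbut-2-en-1-yl)-2-vinylchroman | C=C[C@H]1CCc2c(OC)cc(OCOC)c(CC=C(C)C)c2O1 | intermediate
15 | methyl vinyl ketone | CC(=O)C=C | starting material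
16 | (E)-4-[(R)-5-methoxy-7-(methoxymethoxy)-8-(3-methylbut-2-en-1-yl)chroman-2-yl]but-3-en-2-one | CC(=O)/C=C/[C@H]1CCc2c(OC)cc(OCOC)c(CC=C(C)C)c2O1 | intermediate
17 | dimethyl malonate | COC(=O)CC(=O)OC | starting material
18 | dimethyl 2-{1-[(R)-5-methoxy-7-(methoxymethoxy)-8-(3-methylbut-2-en-1-yl)chroman-2-yl]-3-oxobutyl}malonate (not isolated, epimers at the new CH) | COC(=O)C(C(=O)OC)C(CC(C)=O)[C@H]1CCc2c(OC)cc(OCOC)c(CC=C(C)C)c2O1 | intermediate
19 | methyl 6-[(R)-5-methoxy-7-(methoxymethoxy)-8-(3-methylbut-2-en-1-yl)chroman-2-yl]-2,4-dioxocyclohexane-1-carboxylate (not isolated, as its sodium enolate) | COC(=O)C1C(=O)CC(=O)CC1[C@H]1CCc2c(OC)cc(OCOC)c(CC=C(C)C)c2O1 | intermediate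
20 | 6-[(R)-5-methoxy-7-(methoxymethoxy)-8-(3-methylbut-2-en-1-yl)chroman-2-yl]-2,4-dioxocyclohexane-1-carboxylic acid (not isolated) | OC(=O)C1C(=O)CC(=O)CC1[C@H]1CCc2c(OC)cc(OCOC)c(CC=C(C)C)c2O1 | intermediate
21 | 5-[(R)-5-methoxy-7-(methoxymethoxy)-8-(3-methylbut-2-en-1-yl)chroman-2-yl]cyclohexane-1,3-dione | O=C1CC(=O)CC(C1)[C@H]1CCc2c(OC)cc(OCOC)c(CC=C(C)C)c2O1 | intermediate
22 | 3-methoxy-5-[(R)-5-methoxy-7-(methoxymethoxy)-8-(3-methylbut-2-en-1-yl)chroman-2-yl]cyclohex-2-en-1-one (both C5 epimers) | COC1=CC(=O)CC(C1)[C@H]1CCc2c(OC)cc(OCOC)c(CC=C(C)C)c2O1 | intermediate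
23 | lithium dienolate of 22 (not isolated) | COC1=CC(O[Li])=CC(C1)[C@H]1CCc2c(OC)cc(OCOC)c(CC=C(C)C)c2O1 | intermediate
24 | 3-methoxy-6-(phenylselanyl)-5-[(R)-5-methoxy-7-(methoxymethoxy)-8-(3-methylbut-2-en-1-yl)chroman-2-yl]cyclohex-2-en-1-one (diastereomers) | COC1=CC(=O)C([Se]c2ccccc2)C(C1)[C@H]1CCc2c(OC)cc(OCOC)c(CC=C(C)C)c2O1 | intermediate
25 | selenoxide of 24 (not isolated) | COC1=CC(=O)C([Se](=O)c2ccccc2)C(C1)[C@H]1CCc2c(OC)cc(OCOC)c(CC=C(C)C)c2O1 | intermediate
26 | 3-methoxy-5-[(R)-5-methoxy-7-(methoxymethoxy)-8-(3-methylbut-2-en-1-yl)chroman-2-yl]cyclohexa-2,5-dien-1-one (not isolated) | COC1=CC(=O)C=C(C1)[C@H]1CCc2c(OC)cc(OCOC)c(CC=C(C)C)c2O1 | intermediate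
27 | 3-methoxy-5-[(R)-5-methoxy-7-(methoxymethoxy)-8-(3-methylbut-2-en-1-yl)chroman-2-yl]phenol | COc1cc(O)cc([C@H]2CCc3c(OC)cc(OCOC)c(CC=C(C)C)c3O2)c1 | intermediate
28 | (R)-2-(3-hydroxy-5-methoxyphenyl)-5-methoxy-8-(3-methylbut-2-en-1-yl)chroman-7-ol | COc1cc(O)cc([C@H]2CCc3c(OC)cc(O)c(CC=C(C)C)c3O2)c1 | target

**Step count and risks**

Total steps: 14. Longest linear sequence: 14 steps (1 → 28).

Steps most likely to fail:

Step 10 (key annulation). The enone could lose the γ-proton at C2 before malonate adds, which would erode the configuration or move the double bond out of conjugation; the Claisen closure could also stall at the open adduct. Fallback, setting out from 14 and coming back at 19: cross-metathesis of 14 with methyl acrylate (same ruthenium catalyst) should give methyl (E)-3-[(R)-5-methoxy-7-(methoxymethoxy)-8-(3-methylbut-2-en-1-yl)chroman-2-yl]acrylate F1, whose γ-proton is much less acidic than that of the enone. Michael addition of methyl acetoacetate (NaOMe, MeOH) through its α-carbon should give the keto diester F2. The acetyl methyl group of F2 then closes on the CH2CO2Me ester to give the same cyclic keto ester 19, which is saponified and decarboxylated to 21 as in step 10. The roles of donor and acceptor are exchanged, but ring B arises with the same atoms.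

Step 8 (asymmetric etherification). Ring closure could outpace equilibration of the diastereomeric π-allyl complexes, giving low enantioselectivity. Fallback, setting out from 12 and coming back at 16, with the stereocentre set by a reagent of predictable sense:
- Phenoxide-selective acetylation (Ac2O, K2CO3, acetone, 0 °C) should give 2-[(E)-5-hydroxypent-3-en-1-yl]-3-methoxy-5-(methoxymethoxy)-6-(3-methylbut-2-en-1-yl)phenyl acetate F3.
- Sharpless asymmetric epoxidation (Ti(OiPr)4, L-(+)-diethyl tartrate, t-BuOOH, 4 Å sieves, CH2Cl2, −20 °C) should give the (2S,3S)-epoxy alcohol F4.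
- K2CO3 in MeOH removes the acetate, and the phenoxide opens the epoxide 6-exo at C3 with inversion to give (S)-1-[(R)-5-methoxy-7-(methoxymethoxy)-8-(3-methylbut-2-en-1-yl)chroman-2-yl]ethane-1,2-diol F5.
- NaIO4 (THF–water) cleaves the diol to (R)-5-methoxy-7-(methoxymethoxy)-8-(3-methylbut-2-en-1-yl)chroman-2-carbaldehyde F6.
- Wittig reaction of F6, used at once, with 1-(triphenylphosphoranylidene)propan-2-one (CH2Cl2, 25 °C) gives 16. This also bypasses the cross-metathesis of step 9.

Step 12 (selenenylation before aromatisation). The selenium electrophile could add to the prenyl alkene or to the electron-rich ring A, and the more acidic product could exchange protons with unreacted enolate and be selenenylated twice. Fallback, setting out from 22 and coming back at 27, without selenium: LiN(i-Pr)2 and Me3SiCl (THF, −78 °C) should give the cross-conjugated silyl dienol ether F7. Saegusa–Ito oxidation of F7 with Pd(OAc)2 (1.1 equiv, MeCN, 25 °C) should give dienone 26, which tautomerises to phenol 27.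

**Further compounds**

F1 | step 10 | methyl (E)-3-[(R)-5-methoxy-7-(methoxymethoxy)-8-(3-methylbut-2-en-1-yl)chroman-2-yl]acrylate | COC(=O)/C=C/[C@H]1CCc2c(OC)cc(OCOC)c(CC=C(C)C)c2O1
F2 | step 10 | dimethyl 2-acetyl-3-[(R)-5-methoxy-7-(methoxymethoxy)-8-(3-methylbut-2-en-1-yl)chroman-2-yl]pentanedioate | COC(=O)CC([C@H]1CCc2c(OC)cc(OCOC)c(CC=C(C)C)c2O1)C(C(C)=O)C(=O)OC
F3 | step 8 | 2-[(E)-5-hydroxypent-3-en-1-yl]-3-methoxy-5-(methoxymethoxy)-6-(3-methylbut-2-en-1-yl)phenyl acetate | OC/C=C/CCc1c(OC)cc(OCOC)c(CC=C(C)C)c1OC(C)=O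
F4 | step 8 | 2-{2-[(2S,3S)-3-(hydroxymethyl)oxiran-2-yl]ethyl}-3-methoxy-5-(methoxymethoxy)-6-(3-methylbut-2-en-1-yl)phenyl acetate | OC[C@@H]1O[C@H]1CCc1c(OC)cc(OCOC)c(CC=C(C)C)c1OC(C)=O
F5 | step 8 | (S)-1-[(R)-5-methoxy-7-(methoxymethoxy)-8-(3-methylbut-2-en-1-yl)chroman-2-yl]ethane-1,2-diol | OC[C@H](O)[C@H]1CCc2c(OC)cc(OCOC)c(CC=C(C)C)c2O1
F6 | step 8 | (R)-5-methoxy-7-(methoxymethoxy)-8-(3-methylbut-2-en-1-yl)chroman-2-carbaldehyde | O=C[C@H]1CCc2c(OC)cc(OCOC)c(CC=C(C)C)c2O1
F7 | step 12 | {[3-methoxy-5-((R)-5-methoxy-7-(methoxymethoxy)-8-(3-methylbut-2-en-1-yl)chroman-2-yl)cyclohexa-1,3-dien-1-yl]oxy}trimethylsilane | COC1=CC(O[Si](C)(C)C)=CC(C1)[C@H]1CCc2c(OC)cc(OCOC)c(CC=C(C)C)c2O1
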